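- The north run was charged heavier than the south-east run, yet over its last readings its solid substrate fell at nearly the same molar pace, 0.0109 M h⁻¹ against 0.0116 M h⁻¹.

| setting | south-east | north | flask |
|---|---|---|---|
| solid substrate | 0.25 M | 0.40 M | 0.18 M |
| remark | run made earlier | run made earlier |  |
| time |  |  | 15 h |

- south-east (time / h: solid substrate / %, target / %, isomer of the product B / %): 1.50: 74.5, 2.1, 0; 3.00: 59.1, 4.6, 1.2; 5.00: 45.1, 6.9, 4.1; 6.00: 38.3, 7.9, 6.7; 8.00: 28.7, 8.3, 12.2; 10.0: 19.2, 8.9, 19.1; 12.0: 10.1, 8.9, 27.2
- north (time / h: solid substrate / %, target / %, isomer of the product B / %): 1.00: 87.9, 0.9, 1.0; 1.33: 85.4, 1.6, 0; 2.00: 80.9, 2.4, 0; 3.00: 73.8, 1.6, 1.1; 5.00: 65.4, 4.2, 2.8; 8.00: 55.7, 6.3, 8.6; 12.0: 44.8, 5.4, 16.8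

(each reading ± 0.5 percentage points)

1. why nothing more happens at 15 h, or that something still does (for what has run out or reacted, a solid counts together with what of it has only dissolved) (forward and back rates have come level / all of the solid substrate has reacted / it is still moving)
2. part of the solid substrate that has turned into other species by 15 h (what has only dissolved does not count)
3. the target standing at 15 h, as a percentage of the solid substrate charged
4. the isomer of the product B standing at 15 h, as a percentage of the solid substrate charged

- at the start none of the solid substrate is in solution
- what has only dissolved of solid substrate counts as not reacted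
- a reading or a percentage of target counts all its forms, free or not
- the reaction counts as stopped when no species that holds the solid substrate changes by six tenths of a point or more over the second half of the time

- So I froze the mean as the drain D = 0.0113 M h⁻¹, a pseudo-zero-order stretch. Run back to zero time, the late lines met the axis below their charges by 0.0853 M and 0.0900 M, and I took the mean as the hold-up H = 0.0876 M.
- Up to their first readings the south-east and north runs lost solid substrate at 0.0425 M h⁻¹ and 0.0484 M h⁻¹, so I drew the flask's solid substrate from a starting slope S = 0.0454 M h⁻¹, steeper than D by a factor 4.02.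
- On my drawing, that opening line meets the late line at the knee, t_k = H/(S − D) = 2.56 h, where the drawing has 35.3% of the flask's charge as solid substrate.
- From there the flask's line falls straight to zero at the solid's lifetime t_e, the charge minus H, divided by D: 8.20 h. The asked time lies later.
- The forecast said it is still moving, with conversion 81%, target 10.5% and isomer of the product B 50%, on the ground that “Excess solid (0.095 M) is gone by about 8.3 h”.
- The flask gave it is still moving, with conversion 68.1%, target 8.25% and isomer of the product B 47.8%.

    crystals ⇌ target, rate k1*(cs1 - [target]) while solid is left; crystals form when [target] > cs1 (solubility = 33.0 mM, k = 0.0370 s⁻¹)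
    target ⇌ isomer of the product A (K = 2.50, k = 2.40 × 10⁻⁴ s⁻¹)
    solid substrate ⇌ starting material, rate k3*(cs3 - [starting material]) while solid is left; crystals form when [starting material] > cs3 (solubility = 0.130 M, k = 1.20 × 10⁻⁴ s⁻¹)
    isomer of the product A ⇌ isomer of the product B (K = 31.0, k = 9.60 × 10⁻⁵ s⁻¹)
    starting material ⇌ target (K = 0.420, k = 5.50 × 10⁻⁵ s⁻¹)

- My line gave 4.39% solid substrate in the flask at 7.50 h, and the flask held 4.20%. At the asked time its solid substrate stood at 0%, but starting material, the dissolved form, stood at 31.9%, against the 19.0% unconverted in the forecast, which is its 13 percentage points on conversion. The same flask read at 4.0 h lies before t_e: the line gave 26.3% solid substrate, and that neighbour held 32.1%.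

The earlier runs and the new flask are calculated from invented constants; the scatter is artificial.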